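Readings and results were generated by integration with constants of no real substance; scatter was added.

I started from the charge.

| flask | substrate | remark | time |
|---|---|---|---|
| Wednesday's | 0.067 M | run made earlier |  |
| Friday's | 0.15 M | run made earlier |  |
| flask | 0.10 M |  | 5.0 d |

- Wednesday's (time / d: intermediate A / %, product / %): 0.0833: 23.0, 1.3; 0.125: 31.1, 1.3; 0.250: 41.6, 4.8; 0.500: 37.7, 21.9; 0.833: 26.5, 42.4; 1.67: 10.6, 71.9; 3.00: 3.2, 91.4
- Friday's (time / d: intermediate A / %, product / %): 0.0833: 25.7, 0.3; 0.125: 31.3, 2.3; 0.250: 42.9, 4.8; 0.500: 37.6, 20.7; 0.833: 26.0, 43.1; 1.67: 9.7, 72.6; 3.00: 2.0, 89.5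

(readings scatter by 1 percentage point)

- the best time, 5.0 d at the latest, for intermediate A
- the amount of intermediate A, in percent of the substrate charged, at that time
- the first time at which intermediate A reaches 21%, in the same percent



1. Friday's charge was 2.24 times Wednesday's. Yet at 0.250 d, c(intermediate A) read 42.9% on Friday and 41.6% on Wednesday, a gap of 1.3 percentage points against a scatter of 1 point. So I read apparent first order and carried the percent curve to the 0.10 M flask.

2. Each run's highest reading stood there. Their mean is my reading of the peak height in percent of the charge, 42.2%, and I committed it as the best amount.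

3. I compared rates next. On the run means, intermediate A gained 0.884 d⁻¹ of the charge before that reading and lost 0.184 d⁻¹ after it. A straight drift between the interval midpoints crosses zero at 0.343 d, far before the limit.

4. The chord from zero to the first mean rose 2.92 d⁻¹, which puts 21% at 0.0719 d.

5. That was the weak link. The chord to the second mean rose 2.50 d⁻¹, less steeply, so the curve bent. Letting the chord fall straight with time gave 0.0682 d.

The forecast gave 0.3 d, 42% and 0.066 d: “The two runs agree within scatter although the substrate differs about twofold”. Its best time was earlier than mine.

The flask gave 0.309 d, 42.2% and 0.0661 d.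

    substrate ⇌ dormant form (K = 1.90, k = 0.0760 h⁻¹)
    intermediate B → product (k = 0.270 h⁻¹)
    substrate → intermediate A (k = 0.170 h⁻¹)
    intermediate A → intermediate B (k = 0.0750 h⁻¹)

The 0.10 M flask peaked at 42.2%, beside my reading of 42.2%. The neighbour flask was charged with 0.025 M, a quarter of that charge. I applied the same reckoning to it and carried 42.2% over unchanged. The neighbour flask peaked at 42.2%. At 5.0 d it held 97.2% product, and 0.26% of its substrate was still unbound.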